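I decided to read the plateaus of the earlier runs, not their early readings.

| flask | substrate | temperature | remark | time |
|---|---|---|---|---|
| amber | 10 mM | 10 °C | run made earlier |  |
| blue | 40 mM | 32 °C | run made earlier |  |
| cedar | 20 mM |  | at 0 °C until 2.0 h, from then on at 40 °C | 10 h |
| birch | 20 mM |  | at 0 °C throughout | 10 h |

amber run (percent of the substrate charged): time / h: target / % = 1.00: 36.6; 2.00: 35.9; 3.00: 32.8; 4.00: 30.8; 5.00: 29.8; 6.00: 30.7

blue run (percent of the substrate charged): time / min: target / % = 8.00: 49.3; 25.0: 63.5; 50.0: 64.5; 60.0: 65.6; 90.0: 64.5; 120: 64.2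

(scatter of a reading: 0.5 percentage points)

* the winner by amount of target, in percent of the substrate charged; "neither" if no more than 2 percentage points parts them (cedar / birch / neither)
* how much target is there at the end, in percent of the substrate charged: cedar
* how much target is there at the end, in percent of the substrate charged: birch

Substrate was the one charge, so its balance put every percent either in target or in something else. Amber, with [substrate] at 10 mM, levelled near 30.4% target, and blue, at 40 mM, near 64.7%. So I took target over the rest of the charge as a plateau quotient, an apparent equilibrium constant: 0.437 at 10 °C and 1.83 at 32 °C. But the two runs differ in charge as well as temperature, so I assumed that the charge did not matter and drew a van 't Hoff line, with slope 46.8 kJ mol⁻¹.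

The line gave 2.94, the plateau quotient at 40 °C, which is 74.6% target. Blue stood near its plateau by 25.0 min, and cedar had 8.00 h hot, longer than that, so I committed to this share for cedar. At 0 °C the line gave 0.211, or 17.4% target. But amber, though warmer, took about 5.00 h to level off, so I expected birch to end above that share.

The forecast chose cedar, with cedar at 69% (56% to 80%) and birch at 30% (20% to 40%). It put cedar lower than I did, since “the lower concentration may pull that down”.

The flask gave cedar: cedar 74.0%, birch 23.5%.

    substrate ⇌ intermediate A (K = 1.40, k = 1.30 × 10⁻⁴ s⁻¹, Ea = 76.0 kJ mol⁻¹, ΔH = −30.0 kJ mol⁻¹)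
    intermediate A → target (k = 3.20 × 10⁻⁴ s⁻¹, Ea = 94.0 kJ mol⁻¹)
    intermediate A → intermediate B (k = 1.10 × 10⁻⁵ s⁻¹, Ea = 86.0 kJ mol⁻¹)
    intermediate B ⇌ intermediate C (K = 0.320, k = 1.10 × 10⁻⁴ s⁻¹, Ea = 77.0 kJ mol⁻¹, ΔH = 30.0 kJ mol⁻¹)
    target ⇌ isomer of the product (K = 4.70, k = 9.80 × 10⁻⁵ s⁻¹, Ea = 80.0 kJ mol⁻¹, ΔH = −48.0 kJ mol⁻¹)
    (constants at 0 °C)

Cedar's end was a quotient of 2.85 against my 2.94, and its rest included 23.4% isomer of the product. Birch still held 3.1% substrate at 10 h, and by 100 h it read 17.0% target. The neighbouring flask, cedar read at 2.5 h, had been hot for 30.0 min, longer than blue's 25.0 min, so I held it to the same 2.94. It read 74.0% target, a quotient of 2.85, with 0% substrate left.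

All runs are simulated on assumed constants, noise included.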